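**Assumptions (one line each)**
- 7-Methyljuglone (1) is purchased; it is sold as a natural-product standard.
- The target SMILES has no stereodescriptors. I treat the tetra-ortho-substituted biaryl axis as unspecified (racemic or freely interconverting), so there are no stereocentres to set.
- Under basic conditions the 5-phenolate makes C4=O less electrophilic, so nucleophiles add at C3, which is β to the C1=O carbonyl.

## Retrosynthetic overview
1. Target (4) → disconnect both vinylogous-ester C3–OEt bonds (oxa-Michael addition of EtOH, then reoxidation) → isodiospyrin (2).
2. Isodiospyrin (2) → disconnect the C6–C6′ biaryl bond (oxidative phenol coupling, the biomimetic step) → two equivalents of 7-methyljuglone (1).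
3. Both naphthoquinone rings are already present in (1), so no ring is formed in this route. The order is biaryl coupling first, then C3/C3′ ethoxylation.

## Route

**Step 1**
Reactants: 1, 7-methyljuglone (5-hydroxy-7-methylnaphthalene-1,4-dione), 2 equiv
Product: 2, isodiospyrin (6,6′-bi-7-methyljuglone)
Conditions: Ag2O (4 equiv), CHCl3, rt, dark, 24 h; chromatographic separation of regioisomers
Reagents that add atoms: none (Ag2O is only an oxidant; the product loses 2 H)
Why: Ag(I) oxidises the phenol to a phenoxyl radical that couples ortho to OH (biomimetic oxidative phenol coupling). Coupling at C6 is favoured because it gives the least hindered tetra-ortho biaryl (OH and Me flanking the bond, rather than Me and peri C=O as in 8,8′). There is no stereocentre, and the axis is left unspecified.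

**Step 2**
Reactants: 2, isodiospyrin; 3, ethanol
Product: 4, 3,3′-diethoxyisodiospyrin (target)
Conditions: NaOEt (2.5 equiv), EtOH/THF 1:1, 0 °C → rt, open to air, 16 h; then 1 M HCl work-up
Reagents that add atoms: ethanol, CCO; sodium ethoxide, CC[O-].[Na+]
Why: This is an oxa-Michael addition of ethoxide followed by air reoxidation of the ethoxy-hydroquinone (oxidative alkoxylation of a quinone). The phenolate deactivates the chelated C4=O, so ethoxide adds at C3 (β to C1=O). Two such additions, one per quinone ring, give the bis-vinylogous ester. The HCl work-up reprotonates the phenolates and restores the chelated peri-OH. No stereocentre is formed.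

## Checks
- **Structure:** The target has two 3-ethoxy-5-hydroxy-7-methyl-1,4-naphthoquinone units joined at C6–C6′. Each OEt sits α to the C4=O that is peri to the OH (the C(OEt)–C(=O)–c(ring fusion)–c(OH) pattern in the SMILES). This matches Step 2.
- **Atom balance, Step 1:** 2 × C11H8O3 → C22H14O6 + 2 H (taken up by Ag2O).
- **Atom balance, Step 2:** C22H14O6 + 2 EtOH − 4 H (air oxidation) → C26H22O8, which is the target formula.
- **Functional-group survival:** The quinones and phenols survive Ag2O. In Step 2 the aryl C–C bond, methyl groups and phenolate are inert. The vinylogous-ester OEt survives the dilute-acid work-up.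
- **Stereo:** There are no stereocentres. No step creates or scrambles one.

## Compound list
1 | 7-methyljuglone (5-hydroxy-7-methylnaphthalene-1,4-dione) | Cc1cc(O)c2C(=O)C=CC(=O)c2c1 | starting material
2 | isodiospyrin (6,6′-bi-7-methyljuglone) | Cc1cc2C(=O)C=CC(=O)c2c(O)c1-c1c(C)cc2C(=O)C=CC(=O)c2c1O | intermediate
3 | ethanol | CCO | starting material
4 | 3,3′-diethoxyisodiospyrin | CCOC1=CC(=O)c2cc(C)c(-c3c(C)cc(O)c4c3C(=O)C=C(OCC)C4=O)c(O)c2C1=O | target

## Totals
- Total step count: 2
- Longest linear sequence: 2

## Three steps most likely to fail
1. **Step 1, regioselectivity of the oxidative coupling.** Mixtures of 6,6′, 6,8′ and 8,8′ dimers, or coupling of the phenol onto quinone C2 (diospyrin-type 2,6′ linkage), are possible.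
   - Fallback: a regio-defined cross-coupling. Convert 7-methyljuglone to its hydroquinone trimethyl ether, install iodine at C6 by ortho-lithiation directed by a 5-OCONEt2 group, and run a Pd or Cu homocoupling. Then oxidise with CAN and remove the peri-protecting group under mild conditions.
2. **Step 2, C3 versus C2 selectivity and yield.** Ethoxide may add at C2, or the quinone and hydroquinone may undergo redox exchange and decomposition.
   - Fallback: epoxidise isodiospyrin with alkaline H2O2 and open the epoxides to the 3,3′-dihydroxy compound. Then O-ethylate with EtI and Ag2O to lock in the ethoxy positions.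
3. **Step 2, double addition on a poorly soluble dimer.** This risks mono-ethoxylation or over-oxidation.
   - Fallback: swap the order. Ethoxylate 7-methyljuglone first (monomer, easier to purify and separate isomers), then do the oxidative dimerisation as the last step.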